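**Retrosynthetic overview**
1. Macrolactone (last ring): C7–C8 by intramolecular Sonogashira coupling of seco-ester 31, then Z-selective semireduction of the enyne; C2=C3 and the ester link by Still–Gennari union of phosphonate 22 with aldehyde 30.
2. C11 by catalytic asymmetric propargylboration of a Z-enal; C12=C13 by Still–Gennari olefination of oxolane aldehyde 14.
3. Oxirane (second ring): Shi epoxidation of the distal alkene of the sorbyl diene in 12.
4. Oxolane (first ring): Et3SiH/BF3 opening of 2,7-dioxabicyclo[2.2.1]heptane 11, whose two rings close in one acid-catalysed transketalisation of keto acetonide 10.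
5. 10 comes from an Evans syn aldol (sorbaldehyde) and a Mukaiyama aldol with (R)-glyceraldehyde acetonide; ring order: bicyclic ketal (oxolane + dioxolane) → oxirane → macrolactone.

Assumption: the SMILES is read as (2Z,4S,6E,8Z,11R,12Z,14R,15S,17R,18R,19R,20E,22R,23R), C1 being the lactone carbonyl and C24 the epoxide methyl; these positions (and O13, O14 for the oxygens on C13, C14) are used as locants for late intermediates.

Step 1
Reactants: 1 (4S)-4-benzyl-3-propanoyl-1,3-oxazolidin-2-one; 2 (2E,4E)-hexa-2,4-dienal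
Product: 3 (4S)-4-benzyl-3-[(2S,3R,4E,6E)-3-hydroxy-2-methylocta-4,6-dienoyl]-1,3-oxazolidin-2-one
Conditions: Bu2BOTf, Et3N, CH2Cl2, −78 → 0 °C; then pH 7 buffer, MeOH, H2O2
Reagents that add atoms: none
Why: Evans boron syn-aldol, in which the Z-boron enolate reacts through a chair Zimmerman–Traxler transition state on the face left open by the benzyl auxiliary and so sets C18 (methyl) and C19 (oxygen) as the 2S,3R syn pair.

Step 2
Reactants: 3 (4S)-4-benzyl-3-[(2S,3R,4E,6E)-3-hydroxy-2-methylocta-4,6-dienoyl]-1,3-oxazolidin-2-one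
Product: 4 (2S,3R,4E,6E)-3-hydroxy-N-methoxy-N,2-dimethylocta-4,6-dienamide
Conditions: MeNH(OMe)·HCl, AlMe3, THF, −20 → 0 °C
Reagents that add atoms: N,O-dimethylhydroxylamine hydrochloride, CNOC.Cl
Why: Weinreb transamidation by the aluminium amide, directed to the exocyclic imide carbonyl by the free β-hydroxyl, releases the auxiliary without touching the two stereocentres.

Step 3
Reactants: 4 (2S,3R,4E,6E)-3-hydroxy-N-methoxy-N,2-dimethylocta-4,6-dienamide
Product: 5 (2S,3R,4E,6E)-3-(tert-butyldimethylsilyloxy)-N-methoxy-N,2-dimethylocta-4,6-dienamide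
Conditions: TBSOTf, 2,6-lutidine, CH2Cl2, −78 °C
Reagents that add atoms: tert-butyldimethylsilyl triflate, CC(C)(C)[Si](C)(C)OS(=O)(=O)C(F)(F)F
Why: Silyl ether formation blocks the C19 hydroxyl for the enolate, oxonium and Lewis acid steps that follow and later steers the epoxidation to the distal alkene.

Step 4
Reactants: 5 (2S,3R,4E,6E)-3-(tert-butyldimethylsilyloxy)-N-methoxy-N,2-dimethylocta-4,6-dienamide
Product: 6 (3S,4R,5E,7E)-4-(tert-butyldimethylsilyloxy)-3-methylnona-5,7-dien-2-one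
Conditions: MeMgBr, THF, 0 °C
Reagents that add atoms: methylmagnesium bromide, C[Mg]Br
Why: Weinreb ketone synthesis, in which the chelated tetrahedral intermediate stops the addition at the methyl ketone (C16–C17) and avoids enolisation at C18.

Step 5
Reactants: 6 (3S,4R,5E,7E)-4-(tert-butyldimethylsilyloxy)-3-methylnona-5,7-dien-2-one; 7 (4R)-2,2-dimethyl-1,3-dioxolane-4-carbaldehyde
Product: 9 (1S,4S,5R,6E,8E)-5-(tert-butyldimethylsilyloxy)-1-[(4R)-2,2-dimethyl-1,3-dioxolan-4-yl]-1-hydroxy-4-methyldeca-6,8-dien-3-one, via trimethylsilyl enol ether 8 (not isolated)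
Conditions: LiN(SiMe3)2, Me3SiCl, THF, −78 °C; then 7, BF3·OEt2, CH2Cl2, −78 °C
Reagents that add atoms: none
Why: Mukaiyama aldol of the kinetic (methyl-side) enol silane, with Felkin–Anh addition to the α-alkoxy aldehyde under non-chelating BF3 giving the 14,15-anti adduct, so C15 is set S next to the chiral-pool C14.

Step 6
Reactants: 9 (1S,4S,5R,6E,8E)-5-(tert-butyldimethylsilyloxy)-1-[(4R)-2,2-dimethyl-1,3-dioxolan-4-yl]-1-hydroxy-4-methyldeca-6,8-dien-3-one
Product: 10 (1S,4S,5R,6E,8E)-5-(tert-butyldimethylsilyloxy)-1-[(4R)-2,2-dimethyl-1,3-dioxolan-4-yl]-1-methoxy-4-methyldeca-6,8-dien-3-one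
Conditions: Me3OBF4, 1,8-bis(dimethylamino)naphthalene, CH2Cl2, 0 °C → rt
Reagents that add atoms: trimethyloxonium tetrafluoroborate, C[O+](C)C.F[B-](F)(F)F
Why: O-methylation with Meerwein's salt under non-basic conditions installs the C15 methyl ether without retro-aldol or β-elimination of the β-hydroxy ketone.

Step 7
Reactants: 10 (1S,4S,5R,6E,8E)-5-(tert-butyldimethylsilyloxy)-1-[(4R)-2,2-dimethyl-1,3-dioxolan-4-yl]-1-methoxy-4-methyldeca-6,8-dien-3-one
Product: 11 (1S,4R,5S)-1-[(2S,3R,4E,6E)-3-(tert-butyldimethylsilyloxy)octa-4,6-dien-2-yl]-5-methoxy-2,7-dioxabicyclo[2.2.1]heptane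
Conditions: camphorsulfonic acid (10 mol %), CH2Cl2, 0 °C → rt, acetone stripped off under reduced pressure
Reagents that add atoms: none
Why: Acid-catalysed intramolecular transketalisation, in which O14 and O13 of the opened acetonide add in turn to the C17 ketone and acetone leaves, so the oxolane ring and the 1,3-dioxolane ring of the bicyclic ketal both close in this one operation and the bicycle fixes C17.

Step 8
Reactants: 11 (1S,4R,5S)-1-[(2S,3R,4E,6E)-3-(tert-butyldimethylsilyloxy)octa-4,6-dien-2-yl]-5-methoxy-2,7-dioxabicyclo[2.2.1]heptane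
Product: 12 [(2R,3S,5R)-5-[(2R,3R,4E,6E)-3-(tert-butyldimethylsilyloxy)octa-4,6-dien-2-yl]-3-methoxyoxolan-2-yl]methanol
Conditions: Et3SiH, BF3·OEt2, CH2Cl2, −78 → −40 °C
Reagents that add atoms: none
Why: Proposed new method: BF3 binds the less hindered bridge oxygen O13 and ionises the C17–O13 bond of the strained ketal to the five-membered oxocarbenium ion, which Et3SiH reduces by inside attack on the envelope with the C15 methoxy group pseudoaxial (hydride cis to OMe and trans to the C14 arm), so C17 becomes R with the 2,5-cis pattern and the C13 hydroxyl is freed; the closest known reactions are the Et3SiH/Lewis acid reductive opening of 6,8-dioxabicyclo[3.2.1]octanes and 1,6-anhydro sugars and the Et3SiH/BF3 reduction of 2-deoxyribofuranosyl hemiketals to β-C-glycosides.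

Step 9
Reactants: 12 [(2R,3S,5R)-5-[(2R,3R,4E,6E)-3-(tert-butyldimethylsilyloxy)octa-4,6-dien-2-yl]-3-methoxyoxolan-2-yl]methanol
Product: 13 [(2R,3S,5R)-5-[(2R,3R,4E)-3-(tert-butyldimethylsilyloxy)-5-[(2R,3R)-3-methyloxiran-2-yl]pent-4-en-2-yl]-3-methoxyoxolan-2-yl]methanol
Conditions: D-fructose-derived Shi ketone (30 mol %), Oxone (2KHSO5·KHSO4·K2SO4), K2CO3, Bu4NHSO4, MeCN/(MeO)2CH2/aq. Na2B4O7 buffer, 0 °C
Reagents that add atoms: potassium peroxymonosulfate, [K+].[O-]S(=O)(=O)OO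
Why: Shi dioxirane epoxidation through the spiro transition state attacks only the distal, more electron-rich trans alkene (the proximal one is deactivated and shielded by the allylic silyl ether) and, under catalyst control, gives the (22R,23R)-oxirane.

Step 10
Reactants: 13 [(2R,3S,5R)-5-[(2R,3R,4E)-3-(tert-butyldimethylsilyloxy)-5-[(2R,3R)-3-methyloxiran-2-yl]pent-4-en-2-yl]-3-methoxyoxolan-2-yl]methanol
Product: 14 (2S,3S,5R)-5-[(2R,3R,4E)-3-(tert-butyldimethylsilyloxy)-5-[(2R,3R)-3-methyloxiran-2-yl]pent-4-en-2-yl]-3-methoxyoxolane-2-carbaldehyde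
Conditions: Dess–Martin periodinane, NaHCO3, CH2Cl2, 0 °C → rt
Reagents that add atoms: none
Why: Buffered Dess–Martin oxidation gives the C13 aldehyde without epimerising C14 or opening the vinyl oxirane.

Step 11
Reactants: 14 (2S,3S,5R)-5-[(2R,3R,4E)-3-(tert-butyldimethylsilyloxy)-5-[(2R,3R)-3-methyloxiran-2-yl]pent-4-en-2-yl]-3-methoxyoxolane-2-carbaldehyde; 15 methyl 2-[bis(2,2,2-trifluoroethoxy)phosphoryl]propanoate
Product: 16 methyl (2Z)-3-[(2R,3S,5R)-5-[(2R,3R,4E)-3-(tert-butyldimethylsilyloxy)-5-[(2R,3R)-3-methyloxiran-2-yl]pent-4-en-2-yl]-3-methoxyoxolan-2-yl]-2-methylprop-2-enoate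
Conditions: KN(SiMe3)2, 18-crown-6, THF, −78 °C
Reagents that add atoms: none
Why: Still–Gennari olefination, whose fast, irreversible elimination from the kinetically favoured adduct gives the Z-trisubstituted C12=C13 alkene (C11 cis to C14).

Step 12
Reactants: 16 methyl (2Z)-3-[(2R,3S,5R)-5-[(2R,3R,4E)-3-(tert-butyldimethylsilyloxy)-5-[(2R,3R)-3-methyloxiran-2-yl]pent-4-en-2-yl]-3-methoxyoxolan-2-yl]-2-methylprop-2-enoate
Product: 17 (2Z)-3-[(2R,3S,5R)-5-[(2R,3R,4E)-3-(tert-butyldimethylsilyloxy)-5-[(2R,3R)-3-methyloxiran-2-yl]pent-4-en-2-yl]-3-methoxyoxolan-2-yl]-2-methylprop-2-en-1-ol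
Conditions: iBu2AlH, CH2Cl2, −78 °C
Reagents that add atoms: none
Why: Low-temperature 1,2-reduction of the enoate to the Z-allylic alcohol is faster than hydride opening of the vinyl oxirane.

Step 13
Reactants: 17 (2Z)-3-[(2R,3S,5R)-5-[(2R,3R,4E)-3-(tert-butyldimethylsilyloxy)-5-[(2R,3R)-3-methyloxiran-2-yl]pent-4-en-2-yl]-3-methoxyoxolan-2-yl]-2-methylprop-2-en-1-ol
Product: 18 (2Z)-3-[(2R,3S,5R)-5-[(2S,3R,4E)-3-hydroxy-5-[(2R,3R)-3-methyloxiran-2-yl]pent-4-en-2-yl]-3-methoxyoxolan-2-yl]-2-methylprop-2-en-1-ol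
Conditions: Bu4NF, THF, 0 °C → rt
Reagents that add atoms: none
Why: Fluoride desilylation frees the C19 hydroxyl under basic conditions that the vinyl oxirane tolerates (the 18S label is a priority change only).

Step 14
Reactants: 18 (2Z)-3-[(2R,3S,5R)-5-[(2S,3R,4E)-3-hydroxy-5-[(2R,3R)-3-methyloxiran-2-yl]pent-4-en-2-yl]-3-methoxyoxolan-2-yl]-2-methylprop-2-en-1-ol
Product: 19 (2Z)-3-[(2R,3S,5R)-5-[(2S,3R,4E)-3-hydroxy-5-[(2R,3R)-3-methyloxiran-2-yl]pent-4-en-2-yl]-3-methoxyoxolan-2-yl]-2-methylprop-2-enal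
Conditions: TEMPO (10 mol %), PhI(OAc)2, CH2Cl2, rt
Reagents that add atoms: none
Why: Oxoammonium (TEMPO) oxidation is selective for the primary allylic alcohol over the hindered secondary C19 alcohol and does not isomerise the Z-enal.

Step 15
Reactants: 15 methyl 2-[bis(2,2,2-trifluoroethoxy)phosphoryl]propanoate
Product: 20 2-[bis(2,2,2-trifluoroethoxy)phosphoryl]propanoic acid
Conditions: LiOH (1.05 equiv), THF/H2O, 0 °C; then 1 M HCl
Reagents that add atoms: lithium hydroxide, [Li+].[OH-]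
Why: Saponification of the carboxylic methyl ester at 0 °C is faster than attack at phosphorus, and the carboxylate formed protects the phosphonate from further hydroxide.

Step 16
Reactants: 19 (2Z)-3-[(2R,3S,5R)-5-[(2S,3R,4E)-3-hydroxy-5-[(2R,3R)-3-methyloxiran-2-yl]pent-4-en-2-yl]-3-methoxyoxolan-2-yl]-2-methylprop-2-enal; 20 2-[bis(2,2,2-trifluoroethoxy)phosphoryl]propanoic acid
Product: 21 C11–C24 Z-enal carrying the 2-[bis(2,2,2-trifluoroethoxy)phosphoryl]propanoate ester on O19 (12Z,14R,15S,17R,18R,19R,20E,22R,23R; both epimers at the P-bearing carbon)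
Conditions: DCC, CH2Cl2, 0 °C → rt (no DMAP)
Reagents that add atoms: none
Why: Carbodiimide esterification of the phosphonoalkanoic acid (through its ketene) acylates the only free hydroxyl and, without a nucleophilic catalyst, leaves the Z-enal geometry intact.

Step 17
Reactants: 21 C11–C24 Z-enal carrying the 2-[bis(2,2,2-trifluoroethoxy)phosphoryl]propanoate ester on O19
Product: 22 C8–C24 homopropargylic alcohol phosphonate (11R,12Z,14R,15S,17R,18R,19R,20E,22R,23R)
Conditions: allenylboronic acid pinacol ester, (R)-TRIP phosphoric acid (10 mol %), 4 Å MS, toluene, −20 °C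
Reagents that add atoms: allenylboronic acid pinacol ester, C=C=CB1OC(C)(C)C(C)(C)O1
Why: Chiral phosphoric acid catalysed propargylboration through a six-membered chair transition state adds to the Re face of the enal under catalyst control and sets C11 as R, under base-free conditions that leave the phosphonate untouched; the (R)-catalyst is chosen by analogy with aryl and alkenyl aldehydes and would be exchanged for its antipode if the sense proved opposite.

Step 18
Reactants: 23 prop-2-yn-1-ol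
Product: 25 (2E)-3-iodo-2-methylprop-2-en-1-ol, via alkenylalane 24 (not isolated)
Conditions: AlMe3, Cp2ZrCl2 (25 mol %), CH2Cl2, 0 °C → rt; then I2, THF, −30 °C
Reagents that add atoms: trimethylaluminium, C[Al](C)C; iodine, II
Why: Negishi zirconium-catalysed carboalumination adds methyl and aluminium syn across the alkyne and iodinolysis proceeds with retention, giving the E-vinyl iodide (C6 methyl, C7 iodide).

Step 19
Reactants: 25 (2E)-3-iodo-2-methylprop-2-en-1-ol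
Product: 26 (2E)-3-iodo-2-methylprop-2-enal
Conditions: MnO2, CH2Cl2, rt
Reagents that add atoms: none
Why: MnO2 oxidation of the allylic alcohol gives the enal without isomerising the vinyl iodide.

Step 20
Reactants: 26 (2E)-3-iodo-2-methylprop-2-enal; 27 (4R)-4-benzyl-3-propanoyl-1,3-thiazolidine-2-thione
Product: 28 (2R,3R,4E)-1-[(4R)-4-benzyl-2-sulfanylidene-1,3-thiazolidin-3-yl]-3-hydroxy-5-iodo-2,4-dimethylpent-4-en-1-one
Conditions: TiCl4, iPr2NEt, N-methylpyrrolidinone, CH2Cl2, 0 → −78 °C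
Reagents that add atoms: none
Why: Crimmins titanium enolate aldol through the non-chelated chair transition state gives the Evans-syn adduct, which sets C4 (the later 4S centre) with C5 as a temporary carbinol.

Step 21
Reactants: 28 (2R,3R,4E)-1-[(4R)-4-benzyl-2-sulfanylidene-1,3-thiazolidin-3-yl]-3-hydroxy-5-iodo-2,4-dimethylpent-4-en-1-one
Product: 29 (2R,3R,4E)-1-[(4R)-4-benzyl-2-sulfanylidene-1,3-thiazolidin-3-yl]-5-iodo-2,4-dimethyl-3-(triethylsilyloxy)pent-4-en-1-one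
Conditions: Et3SiOTf, 2,6-lutidine, CH2Cl2, −78 °C
Reagents that add atoms: triethylsilyl triflate, CC[Si](CC)(CC)OS(=O)(=O)C(F)(F)F
Why: Silylation masks C5 as a carbinol ether so that the base-labile C4 centre is carried at the alcohol oxidation level until the end.

Step 22
Reactants: 29 (2R,3R,4E)-1-[(4R)-4-benzyl-2-sulfanylidene-1,3-thiazolidin-3-yl]-5-iodo-2,4-dimethyl-3-(triethylsilyloxy)pent-4-en-1-one
Product: 30 (2R,3R,4E)-5-iodo-2,4-dimethyl-3-(triethylsilyloxy)pent-4-enal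
Conditions: iBu2AlH, CH2Cl2, −78 °C
Reagents that add atoms: none
Why: The N-acylthiazolidinethione is reduced directly to the aldehyde through a stable tetrahedral aluminium intermediate, releasing the auxiliary.

Step 23
Reactants: 22 C8–C24 homopropargylic alcohol phosphonate; 30 (2R,3R,4E)-5-iodo-2,4-dimethyl-3-(triethylsilyloxy)pent-4-enal
Product: 31 open-chain C1–C24 seco-ester, the (2Z,4S,5R,6E)-7-iodo-2,4,6-trimethyl-5-(triethylsilyloxy)hepta-2,6-dienoate of O19 with free C8 alkyne and C11 hydroxyl (11R,12Z,14R,15S,17R,18R,19R,20E,22R,23R)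
Conditions: KN(SiMe3)2 (1.05 equiv), 18-crown-6, THF, −78 °C
Reagents that add atoms: none
Why: Intermolecular Still–Gennari olefination (only the far more acidic phosphonate is deprotonated) joins the fragments and gives the Z-configured C2=C3 enoate without epimerising the α-branched aldehyde.

Step 24
Reactants: 31 open-chain C1–C24 seco-ester
Product: 32 8,9-didehydro macrolactone (macrocyclic enyne), 5-O-triethylsilyl ether (2Z,4S,5R,6E,11R,12Z,14R,15S,17R,18R,19R,20E,22R,23R)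
Conditions: Pd(PPh3)4 (10 mol %), CuI (20 mol %), Et3N, THF, 2 mM, slow addition, rt
Reagents that add atoms: none
Why: Intramolecular Sonogashira coupling of the E-vinyl iodide with the terminal alkyne closes the macrolactone at C7–C8 with retention of the C6=C7 geometry, oxidative addition to the vinyl iodide outpacing ionisation of the vinyl oxirane by zerovalent palladium.

Step 25
Reactants: 32 8,9-didehydro macrolactone, 5-O-triethylsilyl ether
Product: 33 (5R)-5-deoxo-5-(triethylsilyloxy) macrolide with the (6E,8Z)-diene (2Z,4S,5R,6E,8Z,11R,12Z,14R,15S,17R,18R,19R,20E,22R,23R)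
Conditions: Zn dust (pre-activated with Cu(OAc)2 and AgNO3), MeOH/H2O, 40 °C
Reagents that add atoms: none
Why: Boland-type zinc semireduction is selective for the conjugated alkyne and delivers both hydrogens syn, giving the 8Z alkene without hydrogenolysis of the allylic oxirane.

Step 26
Reactants: 33 (5R)-5-deoxo-5-(triethylsilyloxy) macrolide
Product: 34 (5R)-5-deoxo-5-hydroxy macrolide (5,11-diol)
Conditions: HF·pyridine, pyridine, THF, 0 °C
Reagents that add atoms: none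
Why: Buffered fluoride cleavage of the triethylsilyl ether is mild enough for the vinyl oxirane and the enoate.

Step 27
Reactants: 34 (5R)-5-deoxo-5-hydroxy macrolide (5,11-diol)
Product: 35 CNP0117824.1 (target)
Conditions: DDQ (1.2 equiv), CH2Cl2/pH 7 phosphate buffer, 0 °C
Reagents that add atoms: none
Why: DDQ oxidation by hydride abstraction is much faster at the dienylic C5 carbinol (pentadienyl-stabilised cation) than at the mono-allylic C11 carbinol, and its neutral conditions keep the C4 centre next to the new ketone intact.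

**Compound list**
1 | (4S)-4-benzyl-3-propanoyl-1,3-oxazolidin-2-one | CCC(=O)N1[C@@H](Cc2ccccc2)COC1=O | starting material
2 | (2E,4E)-hexa-2,4-dienal | C/C=C/C=C/C=O | starting material
3 | (4S)-4-benzyl-3-[(2S,3R,4E,6E)-3-hydroxy-2-methylocta-4,6-dienoyl]-1,3-oxazolidin-2-one | C/C=C/C=C/[C@@H](O)[C@H](C)C(=O)N1[C@@H](Cc2ccccc2)COC1=O | intermediate
4 | (2S,3R,4E,6E)-3-hydroxy-N-methoxy-N,2-dimethylocta-4,6-dienamide | C/C=C/C=C/[C@@H](O)[C@H](C)C(=O)N(C)OC | intermediate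
5 | (2S,3R,4E,6E)-3-(tert-butyldimethylsilyloxy)-N-methoxy-N,2-dimethylocta-4,6-dienamide | C/C=C/C=C/[C@@H](O[Si](C)(C)C(C)(C)C)[C@H](C)C(=O)N(C)OC | intermediate
6 | (3S,4R,5E,7E)-4-(tert-butyldimethylsilyloxy)-3-methylnona-5,7-dien-2-one | C/C=C/C=C/[C@@H](O[Si](C)(C)C(C)(C)C)[C@H](C)C(C)=O | intermediate
7 | (4R)-2,2-dimethyl-1,3-dioxolane-4-carbaldehyde | O=C[C@H]1COC(C)(C)O1 | starting material
8 | trimethylsilyl enol ether of 6, (2E,4E,6R,7S)-6-(tert-butyldimethylsilyloxy)-7-methyl-8-(trimethylsilyloxy)nona-2,4,8-triene | C/C=C/C=C/[C@@H](O[Si](C)(C)C(C)(C)C)[C@H](C)C(=C)O[Si](C)(C)C | intermediate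
9 | (1S,4S,5R,6E,8E)-5-(tert-butyldimethylsilyloxy)-1-[(4R)-2,2-dimethyl-1,3-dioxolan-4-yl]-1-hydroxy-4-methyldeca-6,8-dien-3-one | C/C=C/C=C/[C@@H](O[Si](C)(C)C(C)(C)C)[C@H](C)C(=O)C[C@H](O)[C@H]1COC(C)(C)O1 | intermediate
10 | (1S,4S,5R,6E,8E)-5-(tert-butyldimethylsilyloxy)-1-[(4R)-2,2-dimethyl-1,3-dioxolan-4-yl]-1-methoxy-4-methyldeca-6,8-dien-3-one | C/C=C/C=C/[C@@H](O[Si](C)(C)C(C)(C)C)[C@H](C)C(=O)C[C@H](OC)[C@H]1COC(C)(C)O1 | intermediate
11 | (1S,4R,5S)-1-[(2S,3R,4E,6E)-3-(tert-butyldimethylsilyloxy)octa-4,6-dien-2-yl]-5-methoxy-2,7-dioxabicyclo[2.2.1]heptane | C/C=C/C=C/[C@@H](O[Si](C)(C)C(C)(C)C)[C@H](C)[C@@]12C[C@H](OC)[C@@H](CO1)O2 | intermediate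
12 | [(2R,3S,5R)-5-[(2R,3R,4E,6E)-3-(tert-butyldimethylsilyloxy)octa-4,6-dien-2-yl]-3-methoxyoxolan-2-yl]methanol | C/C=C/C=C/[C@@H](O[Si](C)(C)C(C)(C)C)[C@H](C)[C@H]1C[C@H](OC)[C@H](O1)CO | intermediate
13 | [(2R,3S,5R)-5-[(2R,3R,4E)-3-(tert-butyldimethylsilyloxy)-5-[(2R,3R)-3-methyloxiran-2-yl]pent-4-en-2-yl]-3-methoxyoxolan-2-yl]methanol | C[C@H]1O[C@@H]1/C=C/[C@@H](O[Si](C)(C)C(C)(C)C)[C@H](C)[C@H]1C[C@H](OC)[C@H](O1)CO | intermediate
14 | (2S,3S,5R)-5-[(2R,3R,4E)-3-(tert-butyldimethylsilyloxy)-5-[(2R,3R)-3-methyloxiran-2-yl]pent-4-en-2-yl]-3-methoxyoxolane-2-carbaldehyde | C[C@H]1O[C@@H]1/C=C/[C@@H](O[Si](C)(C)C(C)(C)C)[C@H](C)[C@H]1C[C@H](OC)[C@H](O1)C=O | intermediate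
15 | methyl 2-[bis(2,2,2-trifluoroethoxy)phosphoryl]propanoate | COC(=O)C(C)P(=O)(OCC(F)(F)F)OCC(F)(F)F | starting material
16 | methyl (2Z)-3-[(2R,3S,5R)-5-[(2R,3R,4E)-3-(tert-butyldimethylsilyloxy)-5-[(2R,3R)-3-methyloxiran-2-yl]pent-4-en-2-yl]-3-methoxyoxolan-2-yl]-2-methylprop-2-enoate | C[C@H]1O[C@@H]1/C=C/[C@@H](O[Si](C)(C)C(C)(C)C)[C@H](C)[C@H]1C[C@H](OC)[C@H](O1)/C=C(/C)C(=O)OC | intermediate
17 | (2Z)-3-[(2R,3S,5R)-5-[(2R,3R,4E)-3-(tert-butyldimethylsilyloxy)-5-[(2R,3R)-3-methyloxiran-2-yl]pent-4-en-2-yl]-3-methoxyoxolan-2-yl]-2-methylprop-2-en-1-ol | C[C@H]1O[C@@H]1/C=C/[C@@H](O[Si](C)(C)C(C)(C)C)[C@H](C)[C@H]1C[C@H](OC)[C@H](O1)/C=C(/C)CO | intermediate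
18 | (2Z)-3-[(2R,3S,5R)-5-[(2S,3R,4E)-3-hydroxy-5-[(2R,3R)-3-methyloxiran-2-yl]pent-4-en-2-yl]-3-methoxyoxolan-2-yl]-2-methylprop-2-en-1-ol | C[C@H]1O[C@@H]1/C=C/[C@@H](O)[C@H](C)[C@H]1C[C@H](OC)[C@H](O1)/C=C(/C)CO | intermediate
19 | (2Z)-3-[(2R,3S,5R)-5-[(2S,3R,4E)-3-hydroxy-5-[(2R,3R)-3-methyloxiran-2-yl]pent-4-en-2-yl]-3-methoxyoxolan-2-yl]-2-methylprop-2-enal | C[C@H]1O[C@@H]1/C=C/[C@@H](O)[C@H](C)[C@H]1C[C@H](OC)[C@H](O1)/C=C(/C)C=O | intermediate
20 | 2-[bis(2,2,2-trifluoroethoxy)phosphoryl]propanoic acid (racemic) | CC(C(=O)O)P(=O)(OCC(F)(F)F)OCC(F)(F)F | intermediate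
21 | C11–C24 Z-enal with the 2-[bis(2,2,2-trifluoroethoxy)phosphoryl]propanoate ester on O19 (12Z,14R,15S,17R,18R,19R,20E,22R,23R) | C[C@H]1O[C@@H]1/C=C/[C@@H](OC(=O)C(C)P(=O)(OCC(F)(F)F)OCC(F)(F)F)[C@H](C)[C@H]1C[C@H](OC)[C@H](O1)/C=C(/C)C=O | intermediate
22 | C8–C24 homopropargylic alcohol phosphonate (11R,12Z,14R,15S,17R,18R,19R,20E,22R,23R) | C[C@H]1O[C@@H]1/C=C/[C@@H](OC(=O)C(C)P(=O)(OCC(F)(F)F)OCC(F)(F)F)[C@H](C)[C@H]1C[C@H](OC)[C@H](O1)/C=C(/C)[C@H](O)CC#C | intermediate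
23 | prop-2-yn-1-ol | C#CCO | starting material
24 | alkenylalane, dimethylaluminium (2E)-3-(dimethylalumanyl)-2-methylprop-2-en-1-olate | C[Al](C)/C=C(\C)CO[Al](C)C | intermediate
25 | (2E)-3-iodo-2-methylprop-2-en-1-ol | OC/C(C)=C/I | intermediate
26 | (2E)-3-iodo-2-methylprop-2-enal | O=C/C(C)=C/I | intermediate
27 | (4R)-4-benzyl-3-propanoyl-1,3-thiazolidine-2-thione | CCC(=O)N1[C@H](Cc2ccccc2)CSC1=S | starting material
28 | (2R,3R,4E)-1-[(4R)-4-benzyl-2-sulfanylidene-1,3-thiazolidin-3-yl]-3-hydroxy-5-iodo-2,4-dimethylpent-4-en-1-one | I\C=C(/C)[C@H](O)[C@@H](C)C(=O)N1[C@H](Cc2ccccc2)CSC1=S | intermediate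
29 | (2R,3R,4E)-1-[(4R)-4-benzyl-2-sulfanylidene-1,3-thiazolidin-3-yl]-5-iodo-2,4-dimethyl-3-(triethylsilyloxy)pent-4-en-1-one | I\C=C(/C)[C@H](O[Si](CC)(CC)CC)[C@@H](C)C(=O)N1[C@H](Cc2ccccc2)CSC1=S | intermediate
30 | (2R,3R,4E)-5-iodo-2,4-dimethyl-3-(triethylsilyloxy)pent-4-enal | I\C=C(/C)[C@H](O[Si](CC)(CC)CC)[C@@H](C)C=O | intermediate
31 | open-chain C1–C24 seco-ester with C7 vinyl iodide, C8 terminal alkyne, free 11-OH and 5-O-triethylsilyl ether (2Z,4S,5R,6E,11R,12Z,14R,15S,17R,18R,19R,20E,22R,23R) | C[C@H]1O[C@@H]1/C=C/[C@@H](OC(=O)/C(C)=C\[C@H](C)[C@@H](O[Si](CC)(CC)CC)/C(C)=C/I)[C@H](C)[C@H]1C[C@H](OC)[C@H](O1)/C=C(/C)[C@H](O)CC#C | intermediate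
32 | 8,9-didehydro macrolactone, 5-O-triethylsilyl ether (2Z,4S,5R,6E,11R,12Z,14R,15S,17R,18R,19R,20E,22R,23R) | CO[C@H]1C[C@H]2O[C@@H]1/C=C(/C)[C@H](O)CC#C/C=C(\C)[C@H](O[Si](CC)(CC)CC)[C@@H](C)/C=C(/C)C(=O)O[C@H](/C=C/[C@H]1O[C@@H]1C)[C@@H]2C | intermediate
33 | (5R)-5-deoxo-5-(triethylsilyloxy) macrolide (2Z,4S,5R,6E,8Z,11R,12Z,14R,15S,17R,18R,19R,20E,22R,23R) | CO[C@H]1C[C@H]2O[C@@H]1/C=C(/C)[C@H](O)C/C=C\C=C(/C)[C@H](O[Si](CC)(CC)CC)[C@@H](C)/C=C(/C)C(=O)O[C@H](/C=C/[C@H]1O[C@@H]1C)[C@@H]2C | intermediate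
34 | (5R)-5-deoxo-5-hydroxy macrolide, 5,11-diol (2Z,4S,5R,6E,8Z,11R,12Z,14R,15S,17R,18R,19R,20E,22R,23R) | CO[C@H]1C[C@H]2O[C@@H]1/C=C(/C)[C@H](O)C/C=C\C=C(/C)[C@H](O)[C@@H](C)/C=C(/C)C(=O)O[C@H](/C=C/[C@H]1O[C@@H]1C)[C@@H]2C | intermediate
35 | CNP0117824.1 (2Z,4S,6E,8Z,11R,12Z,14R,15S,17R,18R,19R,20E,22R,23R) | CO[C@H]1C[C@H]2O[C@@H]1/C=C(/C)[C@H](O)C/C=C\C=C(/C)C(=O)[C@@H](C)/C=C(/C)C(=O)O[C@H](/C=C/[C@H]1O[C@@H]1C)[C@@H]2C | target

**Step count and risks**

Total steps: 27. Longest linear sequence: 21 (steps 1–14, 16, 17, 23–27). The west aldehyde 30 takes 5 steps (18–22) and acid 20 one step (15).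

Most likely to fail:

Step 7 (with its opening in step 8). The 2,7-dioxabicyclo[2.2.1]heptane is strained and may oligomerise, lose methanol, or later open to a six-membered ring. The fallback sets out from 10 and closes the oxolane without the bicycle. 60 % aqueous AcOH at rt cleaves the acetonide to the keto diol F1 (in equilibrium with its hemiketals). Pivaloyl chloride and pyridine at −20 °C acylate only the primary C13 hydroxyl to give the keto pivalate F2, which can now close only to the five-membered hemiketal. Et3SiH and BF3·OEt2 at −78 °C reduce that hemiketal to the oxolane pivalate F3, and iBu2AlH at −78 °C removes the ester to rejoin the route at 12.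

Step 24. Slow macrocyclisation under palladium may let the vinyl oxirane ionise, or the ring may not close at C7–C8. The fallback exchanges the two unions and sets out from 22 together with 30. A fast, concentrated intermolecular Sonogashira coupling (Pd(PPh3)4, CuI, Et3N, THF, 0 °C) gives the open-chain enyne aldehyde phosphonate F4. The ring is then closed at C2=C3 by an intramolecular Still–Gennari olefination (K2CO3, 18-crown-6, toluene, 1 mM, rt), which returns to the route at 32.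

Step 27. The C11 allylic alcohol may be oxidised together with the C5 dienylic one. The fallback sets out from 33 and makes the oxidation unambiguous. TBSCl and imidazole in DMF give the 11-O-tert-butyldimethylsilyl ether F5. Buffered HF·pyridine at 0 °C removes only the triethylsilyl group to give the C5 alcohol F6. Dess–Martin periodinane with NaHCO3 gives the C5 ketone F7, and HF·pyridine in THF at rt removes the last silyl group to arrive at 35.

Further compounds
F1 | step 7 | (1S,4S,5R,6E,8E)-5-(tert-butyldimethylsilyloxy)-1-[(1R)-1,2-dihydroxyethyl]-1-methoxy-4-methyldeca-6,8-dien-3-one (keto diol, C13/C14 diol) | C/C=C/C=C/[C@@H](O[Si](C)(C)C(C)(C)C)[C@H](C)C(=O)C[C@H](OC)[C@H](O)CO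
F2 | step 7 | C13 pivalate of F1, (2R,3S,6S,7R,8E,10E)-7-(tert-butyldimethylsilyloxy)-2-hydroxy-3-methoxy-6-methyl-5-oxododeca-8,10-dien-1-yl 2,2-dimethylpropanoate | C/C=C/C=C/[C@@H](O[Si](C)(C)C(C)(C)C)[C@H](C)C(=O)C[C@H](OC)[C@H](O)COC(=O)C(C)(C)C
F3 | step 7 | [(2R,3S,5R)-5-[(2R,3R,4E,6E)-3-(tert-butyldimethylsilyloxy)octa-4,6-dien-2-yl]-3-methoxyoxolan-2-yl]methyl 2,2-dimethylpropanoate | C/C=C/C=C/[C@@H](O[Si](C)(C)C(C)(C)C)[C@H](C)[C@H]1C[C@H](OC)[C@H](O1)COC(=O)C(C)(C)C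
F4 | step 24 | open-chain C3–C24 enyne with C3 aldehyde, 5-O-triethylsilyl ether, free 11-OH and the phosphonopropanoate on O19 (4R,5R,6E,11R,12Z,14R,15S,17R,18R,19R,20E,22R,23R) | C[C@H]1O[C@@H]1/C=C/[C@@H](OC(=O)C(C)P(=O)(OCC(F)(F)F)OCC(F)(F)F)[C@H](C)[C@H]1C[C@H](OC)[C@H](O1)/C=C(/C)[C@H](O)CC#C/C=C(\C)[C@H](O[Si](CC)(CC)CC)[C@@H](C)C=O
F5 | step 27 | 11-O-tert-butyldimethylsilyl ether of 33 (5-O-triethylsilyl, 11-O-TBS macrolide) | CO[C@H]1C[C@H]2O[C@@H]1/C=C(/C)[C@H](O[Si](C)(C)C(C)(C)C)C/C=C\C=C(/C)[C@H](O[Si](CC)(CC)CC)[C@@H](C)/C=C(/C)C(=O)O[C@H](/C=C/[C@H]1O[C@@H]1C)[C@@H]2C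
F6 | step 27 | (5R)-5-deoxo-5-hydroxy macrolide 11-O-tert-butyldimethylsilyl ether | CO[C@H]1C[C@H]2O[C@@H]1/C=C(/C)[C@H](O[Si](C)(C)C(C)(C)C)C/C=C\C=C(/C)[C@H](O)[C@@H](C)/C=C(/C)C(=O)O[C@H](/C=C/[C@H]1O[C@@H]1C)[C@@H]2C
F7 | step 27 | 11-O-tert-butyldimethylsilyl ether of the target | CO[C@H]1C[C@H]2O[C@@H]1/C=C(/C)[C@H](O[Si](C)(C)C(C)(C)C)C/C=C\C=C(/C)C(=O)[C@@H](C)/C=C(/C)C(=O)O[C@H](/C=C/[C@H]1O[C@@H]1C)[C@@H]2C
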